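**Retrosynthetic overview**

1. Ring numbering and enabling feature: in each six-membered ring C1 is the carbonyl carbon between the two substituted carbons, C2 carries the succinate carbon Cα, C3 is the adjacent CH, C4 is the second carbonyl carbon, C5 is CH and C6 carries the geranyl group. Cα–C2–C3–C4 is the α,3-didehydrotoluene pattern (ester-bearing exocyclic carbon on C2, unsubstituted C3, C4 meta to C2), so closing C2–C3 from an enyne-allene leaves one radical on Cα and one on C4.
2. Last disconnections: both C4 carbonyls come from para-oxidation of a meso bis(2,6-disubstituted phenol); the meso configuration comes from base equilibration when the phenol silyl ethers are removed.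
3. Key disconnection: the bis(aryl silyl ether) goes back to two molecules of an acyclic (Z)-enynyl γ-silyloxy ynoate. In one flask: prototropy to the allenoate, Myers–Saito closure of the C2–C3 ring bond, reduction of the C4 σ-radical, and head-to-head coupling of two Cα radicals (central C–C bond, both stereocenters).
4. The acyclic precursor comes from (Z)-2-geranylpent-2-en-4-ynal and methyl propiolate; the enynal comes from geranyl bromide, ethyl acetate, ethyl formate and an ethynyl unit through a chelation-controlled (Z)-enol triflate.
5. Ring order: the two carbocycles are the only rings; each is closed in step 8 (one per precursor molecule) and the two are joined in the same operation, before the quinone oxidation level is reached.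

Key step: step 8

Remark on the chemistry: the two identically substituted stereocenters are (R,S), so the target is the meso diastereomer and only relative configuration has to be controlled; geranyl = (2E)-3,7-dimethylocta-2,6-dien-1-yl throughout.

**Route**

Step 1
Reactants: 1 geranyl bromide; 2 ethyl acetate
Product: 3 ethyl (4E)-5,9-dimethyldeca-4,8-dienoate
Conditions: 2, LiN(i-Pr)2, THF, −78 °C; then 1, DMPU, −78 → −20 °C
Reagents that add atoms: geranyl bromide, BrC/C=C(\C)CCC=C(C)C; ethyl acetate, CCOC(C)=O
Why: SN2 alkylation of the lithium ester enolate by the primary allylic bromide should proceed without allylic transposition, so the E-geranyl unit is transferred intact (enolate alkylation).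

Step 2
Reactants: 3; 4 ethyl formate
Product: 5 ethyl (4E)-2-formyl-5,9-dimethyldeca-4,8-dienoate (racemic, mainly as its hydroxymethylene enol)
Conditions: LiN(i-Pr)2, THF, −78 °C; then 4, −78 → 0 °C; aq. HCl to pH 4
Reagents that add atoms: ethyl formate, CCOC=O
Why: Crossed Claisen condensation of the ester enolate with non-enolizable ethyl formate, driven by deprotonation of the β-formyl ester by the liberated ethoxide.

Step 3
Reactants: 5; 6 N-phenylbis(trifluoromethanesulfonimide)
Product: 7 ethyl (2Z)-2-geranyl-3-[(trifluoromethylsulfonyl)oxy]prop-2-enoate
Conditions: NaH, THF, 0 °C; then 6, 0 °C → rt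
Reagents that add atoms: N-phenylbis(trifluoromethanesulfonimide), O=S(=O)(N(c1ccccc1)S(=O)(=O)C(F)(F)F)C(F)(F)F
Why: O-sulfonylation of the sodium enolate, held as the Z chelate between formyl and ester oxygens, should give the enol triflate with the triflate cis to the ester (chelation-controlled enol triflate formation), which fixes the alkene geometry needed for the ring closure.

Step 4
Reactants: 7; 8 ethynylmagnesium bromide
Product: 9 ethyl (2Z)-2-geranylpent-2-en-4-ynoate
Conditions: 8, ZnBr2, THF, 0 °C; then 7, Pd(PPh3)4 (5 mol %), rt
Reagents that add atoms: ethynylmagnesium bromide, C#C[Mg]Br (transmetalated in the flask to ethynylzinc bromide, C#C[Zn]Br)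
Why: Negishi alkynylation of the vinyl triflate proceeds with retention of alkene geometry and delivers the terminal enyne directly, without a silyl protecting group.

Step 5
Reactants: 9
Product: 10 (2Z)-2-geranylpent-2-en-4-yn-1-ol
Conditions: i-Bu2AlH (2.5 equiv), CH2Cl2, −78 °C; aq. potassium sodium tartrate (KNaC4H4O6)
Reagents that add atoms: none
Why: i-Bu2AlH reduces the conjugated ester to the allylic alcohol (1,2-reduction) at low temperature without touching the terminal alkyne or the alkene geometry.

Step 6
Reactants: 10
Product: 11 (2Z)-2-geranylpent-2-en-4-ynal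
Conditions: activated MnO2, CH2Cl2, rt, dark
Reagents that add atoms: none
Why: MnO2 oxidizes the allylic alcohol selectively to the enal under neutral conditions that should preserve the Z geometry.

Step 7
Reactants: 11; 12 methyl propiolate; 13 tert-butyldimethylsilyl trifluoromethanesulfonate
Product: 14 methyl (5Z)-4-[(tert-butyldimethylsilyl)oxy]-5-geranyloct-5-ene-2,7-diynoate (racemic)
Conditions: 12, LiN(SiMe3)2, THF, −78 °C; then 11; then t-BuMe2SiOTf, −78 → −40 °C; pH 7 buffer
Reagents that add atoms: methyl propiolate, COC(=O)C#C; tert-butyldimethylsilyl trifluoromethanesulfonate, CC(C)(C)[Si](C)(C)OS(=O)(=O)C(F)(F)F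
Why: 1,2-Addition of lithium methyl propiolate (too weak a base to deprotonate the free enyne alkyne) to the enal, with silylation of the lithium alkoxide in the flask before any base can isomerize the free γ-hydroxy ynoate; the new carbinol center is racemic and is destroyed in step 8.

Step 8
Reactants: 14 (two molecules)
Product: 18 dimethyl 2,3-bis{2-[(tert-butyldimethylsilyl)oxy]-3-geranylphenyl}butanedioate (meso/racemic mixture), via siloxy enyne-allene 15 (not isolated), via aryl/benzyl σ,π-biradical 16 (not isolated), via benzylic radical 17 (not isolated)
Conditions: DBU (0.1 equiv), benzene (degassed, 0.2 M), rt; then 1,4-cyclohexadiene (2.5 equiv), 60 °C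
Reagents that add atoms: none
Why: Proposed new method: DBU shifts the proton from the silyloxy-bearing carbon to the ester α-carbon and gives γ-silyloxy allenoate 15, in which the allene central carbon (future C2) and the terminal alkyne carbon (future C3) are held cis by the (Z)-alkene; on warming, Myers–Saito cycloaromatization joins exactly these two carbons and closes the benzene ring, leaving σ,π-biradical 16 with one electron in the ring plane at C4 and one on Cα. The closest known reaction type is the Myers–Saito cyclization of enyne-allenes released by base-induced propargyl-to-allene isomerization, in which the σ-radical is reduced by 1,4-cyclohexadiene and self-coupling of the benzylic radical is a recognized termination channel; what is new is to make this coupling the productive outcome by placing an ester on the benzylic carbon. The single ring is closed in the C2–C7 mode of the enyne-allene (formally 6-endo at the alkyne terminus), which an unsubstituted alkyne terminus favors over the five-membered fulvene-type closure. The aryl σ-radical is quenched by the diene at close to the diffusion limit, whereas the ester- and aryl-stabilized radical 17 abstracts hydrogen from the diene only slowly, so that at moderate diene concentration and high radical flux it should end mainly by head-to-head dimerization, which makes the central C–C bond. The two stereocenters are formed in this radical–radical coupling without a controlling element, so a meso/racemic mixture is expected and the meso configuration is secured only in step 9. The selectivities needed are the Z geometry of the enyne (fixed in step 3), six- over five-membered closure (terminal alkyne) and dimerization over reduction of 17 (limited diene; any monomer formed is reconverted as described in the fallback).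

Step 9
Reactants: 18
Product: 19 dimethyl (2R,3S)-2,3-bis(3-geranyl-2-hydroxyphenyl)butanedioate (meso)
Conditions: NaOMe (6 equiv), MeOH/THF, 40 °C, argon; AcOH, 0 °C
Reagents that add atoms: none
Why: Methoxide cleaves both aryl silyl ethers and equilibrates the two ester α-centers (directly or through the transient benzofuranone lactone with its far more acidic α-proton) toward the meso diastereomer, which can place both aryl groups and both esters anti and should therefore be thermodynamically preferred, while methanol makes transesterification degenerate and reopens any lactone (thermodynamic epimerization).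

Step 10
Reactants: 19; 20 potassium nitrosodisulfonate
Product: 21 dimethyl (2R,3S)-2,3-bis(5-geranyl-3,6-dioxocyclohexa-1,4-dien-1-yl)butanedioate (meso; target)
Conditions: (KSO3)2NO (5 equiv), KH2PO4 buffer (pH 6.5), acetone/H2O, 0 °C → rt
Reagents that add atoms: potassium nitrosodisulfonate, [K+].[K+].[O]N(S(=O)(=O)[O-])S(=O)(=O)[O-]
Why: Teuber oxidation converts a phenol with both ortho positions substituted and a free para position into the para-quinone, the new oxygen coming from the nitroxide, under buffered conditions that should leave the trisubstituted alkenes and the base-sensitive α-centers untouched.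

**Compound list**

1 | geranyl bromide | BrC/C=C(\C)CCC=C(C)C | starting material
2 | ethyl acetate | CCOC(C)=O | starting material
3 | ethyl (4E)-5,9-dimethyldeca-4,8-dienoate | CCOC(=O)CC/C=C(\C)CCC=C(C)C | intermediate
4 | ethyl formate | CCOC=O | starting material
5 | ethyl (4E)-2-formyl-5,9-dimethyldeca-4,8-dienoate (racemic) | CCOC(=O)C(C=O)C/C=C(\C)CCC=C(C)C | intermediate
6 | N-phenylbis(trifluoromethanesulfonimide) | O=S(=O)(N(c1ccccc1)S(=O)(=O)C(F)(F)F)C(F)(F)F | starting material
7 | ethyl (2Z)-2-geranyl-3-[(trifluoromethylsulfonyl)oxy]prop-2-enoate | CCOC(=O)/C(C/C=C(\C)CCC=C(C)C)=C\OS(=O)(=O)C(F)(F)F | intermediate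
8 | ethynylmagnesium bromide | C#C[Mg]Br | starting material
9 | ethyl (2Z)-2-geranylpent-2-en-4-ynoate | CCOC(=O)/C(C/C=C(\C)CCC=C(C)C)=C\C#C | intermediate
10 | (2Z)-2-geranylpent-2-en-4-yn-1-ol | OC/C(C/C=C(\C)CCC=C(C)C)=C\C#C | intermediate
11 | (2Z)-2-geranylpent-2-en-4-ynal | O=C/C(C/C=C(\C)CCC=C(C)C)=C\C#C | intermediate
12 | methyl propiolate | COC(=O)C#C | starting material
13 | tert-butyldimethylsilyl trifluoromethanesulfonate | CC(C)(C)[Si](C)(C)OS(=O)(=O)C(F)(F)F | starting material
14 | methyl (5Z)-4-[(tert-butyldimethylsilyl)oxy]-5-geranyloct-5-ene-2,7-diynoate (racemic) | COC(=O)C#CC(O[Si](C)(C)C(C)(C)C)/C(C/C=C(\C)CCC=C(C)C)=C\C#C | intermediate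
15 | methyl (5Z)-4-[(tert-butyldimethylsilyl)oxy]-5-geranylocta-2,3,5-trien-7-ynoate (racemic allene) | COC(=O)C=C=C(O[Si](C)(C)C(C)(C)C)/C(C/C=C(\C)CCC=C(C)C)=C\C#C | intermediate (not isolated)
16 | σ,π-biradical: methyl 2-{2-[(tert-butyldimethylsilyl)oxy]-3-geranylphenyl}acetate with radical sites at the benzylic carbon and at aryl C5 | COC(=O)[CH]c1c[c]cc(C/C=C(\C)CCC=C(C)C)c1O[Si](C)(C)C(C)(C)C | intermediate (not isolated)
17 | benzylic radical: (methoxycarbonyl){2-[(tert-butyldimethylsilyl)oxy]-3-geranylphenyl}methyl | COC(=O)[CH]c1cccc(C/C=C(\C)CCC=C(C)C)c1O[Si](C)(C)C(C)(C)C | intermediate (not isolated)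
18 | dimethyl 2,3-bis{2-[(tert-butyldimethylsilyl)oxy]-3-geranylphenyl}butanedioate (meso/racemic mixture, α-centers not defined) | COC(=O)C(c1cccc(C/C=C(\C)CCC=C(C)C)c1O[Si](C)(C)C(C)(C)C)C(C(=O)OC)c1cccc(C/C=C(\C)CCC=C(C)C)c1O[Si](C)(C)C(C)(C)C | intermediate
19 | dimethyl (2R,3S)-2,3-bis(3-geranyl-2-hydroxyphenyl)butanedioate (meso) | COC(=O)[C@H](c1cccc(C/C=C(\C)CCC=C(C)C)c1O)[C@@H](C(=O)OC)c1cccc(C/C=C(\C)CCC=C(C)C)c1O | intermediate
20 | potassium nitrosodisulfonate | [K+].[K+].[O]N(S(=O)(=O)[O-])S(=O)(=O)[O-] | starting material
21 | dimethyl (2R,3S)-2,3-bis(5-geranyl-3,6-dioxocyclohexa-1,4-dien-1-yl)butanedioate (meso) | COC(=O)[C@H](C1=CC(=O)C=C(C/C=C(\C)CCC=C(C)C)C1=O)[C@@H](C(=O)OC)C1=CC(=O)C=C(C/C=C(\C)CCC=C(C)C)C1=O | target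

Total step count: 10. Longest linear sequence: 10 steps (1 and 2 to 21).

**Steps most likely to fail**

Step 8. The risk is that radical 17 is consumed by cross-termination with cyclohexadienyl radicals (reduction or adduct formation) faster than it dimerizes, or that the base isomerizes 15 further before it cyclizes. The fallback uses known chemistry, sets out from 14 and comes back at 18. The same prototropy and Myers–Saito cyclization is run at high dilution with 1,4-cyclohexadiene as cosolvent, so that both radical sites are reduced and the monomer methyl 2-{2-[(tert-butyldimethylsilyl)oxy]-3-geranylphenyl}acetate F1 is formed. Its lithium enolate (LiN(i-Pr)2, THF, −78 °C) is then coupled oxidatively with I2 (0.5 equiv), an iodine-mediated ester enolate homocoupling, which should give 18 as the same meso/racemic mixture.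

Step 9. The risk is an insufficient thermodynamic bias toward the meso isomer, or lactonization and air oxidation of the phenoxides during the basic equilibration. The fallback sets out from 18 and comes back at 21. The silyl ethers are removed without base (Et3N·3HF, THF, rt), which should give 19 together with its diastereomer dimethyl (2RS,3RS)-2,3-bis(3-geranyl-2-hydroxyphenyl)butanedioate F2. The mixture is oxidized as in step 10 to 21 and dimethyl (2RS,3RS)-2,3-bis(5-geranyl-3,6-dioxocyclohexa-1,4-dien-1-yl)butanedioate F3. Epimerization is then done at the quinone stage, where each α-proton is vinylogous to the C4 carbonyl and should exchange under a catalytic Et3N/AcOH buffer in CH2Cl2. The meso compound 21 is separated by crystallization or chromatography and F3 is recycled.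

Step 3. The risk is loss of geometric control in the enolate sulfonylation (a non-chelated enolate gives the E triflate, whose enyne cannot cyclize), with possible erosion of the Z geometry up to the enal. The fallback sets out from 1 and comes back at 11; it lets a furan ring fix the cis geometry.
- Commercial 4-bromofuran-2-carbaldehyde (O=Cc1cc(Br)co1) is protected with ethylene glycol (TsOH, benzene, reflux) as 2-(4-bromofuran-2-yl)-1,3-dioxolane F4.
- Bromine–lithium exchange (n-BuLi, THF, −78 °C), transmetalation with ZnBr2 and Negishi allylation with 1 (Pd(PPh3)4 cat.) should give 2-(4-geranylfuran-2-yl)-1,3-dioxolane F5.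
- Mild acetal hydrolysis (PPTS, acetone/H2O) gives 4-geranylfuran-2-carbaldehyde F6, and condensation with p-toluenesulfonyl hydrazide gives 4-geranylfuran-2-carbaldehyde N-tosylhydrazone F7.
- Heating the sodium salt of F7 (NaH; toluene, 100 °C; Bamford–Stevens conditions) generates the 2-furylcarbene, which ring-opens to 11 with the alkyne and the formyl group necessarily cis.

Further compounds
F1 | step 8 | methyl 2-{2-[(tert-butyldimethylsilyl)oxy]-3-geranylphenyl}acetate | COC(=O)Cc1cccc(C/C=C(\C)CCC=C(C)C)c1O[Si](C)(C)C(C)(C)C
F2 | step 9 | dimethyl (2RS,3RS)-2,3-bis(3-geranyl-2-hydroxyphenyl)butanedioate (racemic, one enantiomer drawn) | COC(=O)[C@H](c1cccc(C/C=C(\C)CCC=C(C)C)c1O)[C@H](C(=O)OC)c1cccc(C/C=C(\C)CCC=C(C)C)c1O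
F3 | step 9 | dimethyl (2RS,3RS)-2,3-bis(5-geranyl-3,6-dioxocyclohexa-1,4-dien-1-yl)butanedioate (racemic, one enantiomer drawn) | COC(=O)[C@H](C1=CC(=O)C=C(C/C=C(\C)CCC=C(C)C)C1=O)[C@H](C(=O)OC)C1=CC(=O)C=C(C/C=C(\C)CCC=C(C)C)C1=O
F4 | step 3 | 2-(4-bromofuran-2-yl)-1,3-dioxolane | Brc1coc(C2OCCO2)c1
F5 | step 3 | 2-(4-geranylfuran-2-yl)-1,3-dioxolane | O1CCOC1c1cc(C/C=C(\C)CCC=C(C)C)co1
F6 | step 3 | 4-geranylfuran-2-carbaldehyde | O=Cc1cc(C/C=C(\C)CCC=C(C)C)co1
F7 | step 3 | 4-geranylfuran-2-carbaldehyde N-tosylhydrazone | Cc1ccc(cc1)S(=O)(=O)N/N=C/c1cc(C/C=C(\C)CCC=C(C)C)co1
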